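**Retrosynthetic overview**
Ring numbering used throughout: O1–O2–C3 (acetic acid arm)–C4 (methyl)–C5H2–C6 (methyl and chain). The enabling feature is that C6 is a ketal-level ring carbon bonded to ring oxygen O1 and can be unmasked as a peroxycarbenium ion, while its ring neighbour C5 is a CH2 next to C4, which carries a one-carbon branch, so that C5=C4–CH2Si can be an allylsilane.
Target ⇐ primary alcohol ⇐ 4-methylidene-1,2-dioxane (diimide sets C4) ⇐ closure of the only ring, the 1,2-dioxane, at C5–C6 by intramolecular Hosomi–Sakurai attack on a peroxycarbenium ion from an acyclic mixed peroxyketal.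
Peroxyketal ⇐ (3S)-allylic hydroperoxide bearing the 2-(silylmethyl)allyl unit [from (R)-α-hydroxy-γ-butyrolactone by Bunnelle allylsilane synthesis, then SN2 with H2O2] + dimethyl ketal of the (4R,8S) methyl ketone.
Ketone ⇐ (R)-citronellyl bromide (first chain stereocentre, chiral pool) by copper-catalysed alkyl–alkyl coupling, ozonolysis, bromination and catalytic enantioselective conjugate addition to (E)-pent-3-en-2-one (second chain stereocentre).
Order of events: chain stereocentres → C3 (chiral pool, inverted once) → ring closure sets C6 → reduction sets C4 → oxidation level of the arm adjusted last.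

Key step: step 10

Remark on the chemistry: the ligand enantiomer named in step 4 is assumed to deliver the alkyl group to the enone face that gives the (4R) ketone; if a model run shows the opposite sense, the mirror-image ligand is used.

**Step 1**
Reactants: 1 (6R)-8-bromo-2,6-dimethyloct-2-ene [(R)-citronellyl bromide]; 2 2-phenylethylmagnesium chloride
Product: 3 [(5S)-5,9-dimethyldec-8-en-1-yl]benzene
Conditions: Li2CuCl4 (3 mol%), THF, −10 °C → rt
Reagents that add atoms: none
Why: Kochi–Tamura copper-catalysed cross-coupling of a primary alkyl bromide with a primary Grignard reagent leaves the chiral-pool stereocentre untouched, its descriptor changing from R to S only because the substituent priorities change.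

**Step 2**
Reactants: 3 [(5S)-5,9-dimethyldec-8-en-1-yl]benzene
Product: 5 (4S)-4-methyl-8-phenyloctan-1-ol, via (4S)-4-methyl-8-phenyloctanal 4 (not isolated)
Conditions: O3, CH2Cl2/MeOH, −78 °C (indicator dye endpoint); then NaBH4, −78 °C → rt
Reagents that add atoms: ozone, [O-][O+]=O
Why: Ozonolysis cleaves the electron-rich trisubstituted alkene much faster than the monoalkylbenzene, and the borohydride work-up reduces the peroxidic intermediates and aldehyde 4 directly to the primary alcohol.

**Step 3**
Reactants: 5 (4S)-4-methyl-8-phenyloctan-1-ol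
Product: 6 [(5S)-8-bromo-5-methyloctyl]benzene
Conditions: CBr4, PPh3, CH2Cl2, 0 °C → rt
Reagents that add atoms: carbon tetrabromide, BrC(Br)(Br)Br
Why: Appel bromination converts the unhindered primary alcohol under neutral conditions by SN2 displacement of the alkoxyphosphonium ion.

**Step 4**
Reactants: 6 [(5S)-8-bromo-5-methyloctyl]benzene; 7 (E)-pent-3-en-2-one
Product: 9 (4R,8S)-4,8-dimethyl-12-phenyldodecan-2-one, via [(4S)-4-methyl-8-phenyloctyl]magnesium bromide 8 (not isolated)
Conditions: Mg, Et2O, reflux; then slow addition to 7, CuBr·SMe2 (5 mol%), (S)-1-[(R)-2-(diphenylphosphino)ferrocenyl]ethyldicyclohexylphosphine (Josiphos ligand, 6 mol%), t-BuOMe, −75 °C; then 1 M aq. HCl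
Reagents that add atoms: none
Why: Copper-catalysed enantioselective conjugate addition of a Grignard reagent to an acyclic enone sets the (4R) centre under catalyst control, the existing centre being too remote to interfere, while low temperature and slow addition suppress 1,2-addition.

**Step 5**
Reactants: 9 (4R,8S)-4,8-dimethyl-12-phenyldodecan-2-one
Product: 10 [(5S,9R)-11,11-dimethoxy-5,9-dimethyldodecyl]benzene (dimethyl ketal of 9)
Conditions: HC(OMe)3, MeOH, p-TsOH·H2O (2 mol%), rt; Et3N quench
Reagents that add atoms: trimethyl orthoformate, COC(OC)OC; methanol, CO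
Why: Acid-catalysed ketalisation is driven to completion by the orthoformate as water scavenger, and the β-stereocentre cannot epimerise.

**Step 6**
Reactants: 11 (3R)-3-hydroxyoxolan-2-one [(R)-α-hydroxy-γ-butyrolactone]; 12 [(trimethylsilyl)methyl]magnesium chloride
Product: 14 (3R)-4-[(trimethylsilyl)methyl]pent-4-ene-1,3-diol, via (3R)-5-(trimethylsilyl)-4-[(trimethylsilyl)methyl]pentane-1,3,4-triol 13 (not isolated)
Conditions: CeCl3 (anhydrous, 5 equiv), 12 (5 equiv), THF, −78 °C → rt; sat. aq. NH4Cl; crude 13 then SiO2, CH2Cl2, rt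
Reagents that add atoms: none
Why: Bunnelle allylsilane synthesis, in which cerium-mediated double addition to the lactone carbonyl (the hydroxyl is carried as its alkoxide, which also blocks enolisation of the α-stereocentre) is followed by Peterson elimination of the bis(β-silyl) carbinol 13 on silica gel to give the 2-(silylmethyl)allyl unit.

**Step 7**
Reactants: 14 (3R)-4-[(trimethylsilyl)methyl]pent-4-ene-1,3-diol
Product: 15 (3R)-1-[(tert-butyldiphenylsilyl)oxy]-4-[(trimethylsilyl)methyl]pent-4-en-3-ol
Conditions: TBDPSCl (1.05 equiv), imidazole, CH2Cl2, 0 °C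
Reagents that add atoms: tert-butyl(chloro)diphenylsilane, CC(C)(C)[Si](Cl)(c1ccccc1)c1ccccc1
Why: Sterically controlled silylation selects the primary hydroxyl over the secondary allylic one.

**Step 8**
Reactants: 15 (3R)-1-[(tert-butyldiphenylsilyl)oxy]-4-[(trimethylsilyl)methyl]pent-4-en-3-ol
Product: 17 tert-butyl({(3S)-3-hydroperoxy-4-[(trimethylsilyl)methyl]pent-4-en-1-yl}oxy)diphenylsilane, via allylic mesylate 16 (not isolated)
Conditions: MsCl, Et3N, CH2Cl2, −30 °C; then 50% aq. H2O2 (20 equiv), KOH, MeOH/THF, 0 °C
Reagents that add atoms: hydrogen peroxide, OO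
Why: Mesylation followed by SN2 displacement with hydroperoxide anion (the classical sulfonate route to alkyl hydroperoxides) installs the O–O unit with inversion, turning the (3R) alcohol into the (3S) hydroperoxide, while the large excess of H2O2 at 0 °C limits dialkyl peroxide formation and elimination.

**Step 9**
Reactants: 17 tert-butyl({(3S)-3-hydroperoxy-4-[(trimethylsilyl)methyl]pent-4-en-1-yl}oxy)diphenylsilane; 10 [(5S,9R)-11,11-dimethoxy-5,9-dimethyldodecyl]benzene
Product: 18 tert-butyl({(3S)-3-{[(4R,8S)-2-methoxy-4,8-dimethyl-12-phenyldodecan-2-yl]peroxy}-4-[(trimethylsilyl)methyl]pent-4-en-1-yl}oxy)diphenylsilane (both epimers at the ketal carbon)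
Conditions: PPTS (10 mol%), 5 Å molecular sieves, CH2Cl2, rt; filtration through Et3N-deactivated silica
Reagents that add atoms: none
Why: Acid-catalysed transketalisation of a dimethyl ketal with a hydroperoxide gives the mixed monoperoxyketal under an acid too weak to trigger allylation or protodesilylation, and the epimeric ketal centre is irrelevant because it is planarised in step 10.

**Step 10**
Reactants: 18 mixed peroxyketal (both epimers at the ketal carbon)
Product: 20 tert-butyl(2-{(3S,6R)-6-[(2R,6S)-2,6-dimethyl-10-phenyldecyl]-6-methyl-4-methylidene-1,2-dioxan-3-yl}ethoxy)diphenylsilane, via peroxycarbenium ion 19 (not isolated)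
Conditions: TMSOTf (1.1 equiv), 2,6-di-tert-butyl-4-methylpyridine (0.3 equiv), CH2Cl2 (0.02 M), −78 °C; Et3N quench
Reagents that add atoms: none
Why: TMSOTf removes the methoxy group of 18 as MeOSiMe3 to give peroxycarbenium ion 19, whose cationic carbon is attacked by the terminal CH2 of the 2-(silylmethyl)allyl unit, and the resulting β-silyl cation loses the silyl group, which regenerates TMSOTf and leaves the exocyclic methylidene. The closest known reaction type is the Lewis acid-mediated Hosomi–Sakurai allylation of peroxycarbenium ions generated from monoperoxyketals, with the silyl-Prins annulation to 4-methylidenetetrahydropyrans as its ether counterpart. The 1,2-dioxane closes in a 6-endo mode with respect to both the C=O+ and the C=C bond through a chair-like transition state. The new quaternary centre C6 is controlled by the C3 stereocentre: the C3 arm should sit pseudoaxial to avoid A(1,2) strain with the in-plane CH2SiMe3 group on C4, while the larger C6 substituent (the chain) lies anti to the O–O bond of the E-configured cation and becomes equatorial, so that chain and arm end up cis (6R) with the C6 methyl axial. The step needs ionisation of the C–OMe bond and not the C–OO bond, which the preference of the silyl Lewis acid for the more basic ether oxygen and the fast irreversible intramolecular trapping should secure, and it needs the allylsilane to survive, which the hindered pyridine base secures by scavenging triflic acid.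

**Step 11**
Reactants: 20 tert-butyl(2-{(3S,6R)-6-[(2R,6S)-2,6-dimethyl-10-phenyldecyl]-6-methyl-4-methylidene-1,2-dioxan-3-yl}ethoxy)diphenylsilane
Product: 21 tert-butyl(2-{(3S,4S,6R)-6-[(2R,6S)-2,6-dimethyl-10-phenyldecyl]-4,6-dimethyl-1,2-dioxan-3-yl}ethoxy)diphenylsilane
Conditions: KO2CN=NCO2K (large excess, portionwise), AcOH, CH2Cl2/MeOH, 0 °C → rt
Reagents that add atoms: none
Why: Diimide reduction (concerted syn transfer of H2) saturates alkenes without cleaving O–O bonds, and hydrogen should be delivered to the face of the exocyclic alkene opposite to both the C3 arm and the C6 chain, which places the new methyl cis to the arm (4S).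

**Step 12**
Reactants: 21 tert-butyl(2-{(3S,4S,6R)-6-[(2R,6S)-2,6-dimethyl-10-phenyldecyl]-4,6-dimethyl-1,2-dioxan-3-yl}ethoxy)diphenylsilane
Product: 22 2-{(3S,4S,6R)-6-[(2R,6S)-2,6-dimethyl-10-phenyldecyl]-4,6-dimethyl-1,2-dioxan-3-yl}ethan-1-ol
Conditions: HF·pyridine, pyridine, THF, 0 °C → rt
Reagents that add atoms: none
Why: Fluoride-mediated desilylation under non-basic conditions frees the primary alcohol and avoids base-induced Kornblum–DeLaMare cleavage of the peroxide.

**Step 13**
Reactants: 22 2-{(3S,4S,6R)-6-[(2R,6S)-2,6-dimethyl-10-phenyldecyl]-4,6-dimethyl-1,2-dioxan-3-yl}ethan-1-ol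
Product: 23 2-{(3S,4S,6R)-6-[(2R,6S)-2,6-dimethyl-10-phenyldecyl]-4,6-dimethyl-1,2-dioxan-3-yl}acetic acid (target)
Conditions: TEMPO (20 mol%), PhI(OAc)2 (2.5 equiv), MeCN/H2O (1:1), rt
Reagents that add atoms: water, O
Why: Oxoammonium oxidation takes the primary alcohol through the aldehyde hydrate to the acid under mildly acidic conditions that should leave the dialkyl peroxide and the benzylic position untouched and avoid β-elimination of the intermediate β-peroxy aldehyde.

**Compound list**
1 | (6R)-8-bromo-2,6-dimethyloct-2-ene [(R)-citronellyl bromide] | C[C@@H](CCBr)CCC=C(C)C | starting material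
2 | 2-phenylethylmagnesium chloride | Cl[Mg]CCc1ccccc1 | starting material
3 | [(5S)-5,9-dimethyldec-8-en-1-yl]benzene | C[C@@H](CCCCc1ccccc1)CCC=C(C)C | intermediate
4 | (4S)-4-methyl-8-phenyloctanal | C[C@@H](CCCCc1ccccc1)CCC=O | intermediate (not isolated)
5 | (4S)-4-methyl-8-phenyloctan-1-ol | C[C@@H](CCCCc1ccccc1)CCCO | intermediate
6 | [(5S)-8-bromo-5-methyloctyl]benzene | C[C@@H](CCCCc1ccccc1)CCCBr | intermediate
7 | (E)-pent-3-en-2-one | C/C=C/C(C)=O | starting material
8 | [(4S)-4-methyl-8-phenyloctyl]magnesium bromide | C[C@@H](CCCCc1ccccc1)CCC[Mg]Br | intermediate (not isolated)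
9 | (4R,8S)-4,8-dimethyl-12-phenyldodecan-2-one | C[C@@H](CCCCc1ccccc1)CCC[C@@H](C)CC(C)=O | intermediate
10 | [(5S,9R)-11,11-dimethoxy-5,9-dimethyldodecyl]benzene | C[C@@H](CCCCc1ccccc1)CCC[C@@H](C)CC(C)(OC)OC | intermediate
11 | (3R)-3-hydroxyoxolan-2-one | O=C1[C@H](O)CCO1 | starting material
12 | [(trimethylsilyl)methyl]magnesium chloride | C[Si](C)(C)C[Mg]Cl | starting material
13 | (3R)-5-(trimethylsilyl)-4-[(trimethylsilyl)methyl]pentane-1,3,4-triol | OCC[C@@H](O)C(O)(C[Si](C)(C)C)C[Si](C)(C)C | intermediate (not isolated)
14 | (3R)-4-[(trimethylsilyl)methyl]pent-4-ene-1,3-diol | OCC[C@@H](O)C(=C)C[Si](C)(C)C | intermediate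
15 | (3R)-1-[(tert-butyldiphenylsilyl)oxy]-4-[(trimethylsilyl)methyl]pent-4-en-3-ol | C=C(C[Si](C)(C)C)[C@@H](CCO[Si](c1ccccc1)(c1ccccc1)C(C)(C)C)O | intermediate
16 | (3R)-1-[(tert-butyldiphenylsilyl)oxy]-4-[(trimethylsilyl)methyl]pent-4-en-3-yl methanesulfonate | C=C(C[Si](C)(C)C)[C@@H](CCO[Si](c1ccccc1)(c1ccccc1)C(C)(C)C)OS(C)(=O)=O | intermediate (not isolated)
17 | tert-butyl({(3S)-3-hydroperoxy-4-[(trimethylsilyl)methyl]pent-4-en-1-yl}oxy)diphenylsilane | C=C(C[Si](C)(C)C)[C@H](CCO[Si](c1ccccc1)(c1ccccc1)C(C)(C)C)OO | intermediate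
18 | tert-butyl({(3S)-3-{[(4R,8S)-2-methoxy-4,8-dimethyl-12-phenyldodecan-2-yl]peroxy}-4-[(trimethylsilyl)methyl]pent-4-en-1-yl}oxy)diphenylsilane, both epimers at the ketal carbon | C=C(C[Si](C)(C)C)[C@H](CCO[Si](c1ccccc1)(c1ccccc1)C(C)(C)C)OOC(C)(OC)C[C@H](C)CCC[C@@H](C)CCCCc1ccccc1 | intermediate
19 | peroxycarbenium ion formed from 18 by loss of methoxide | C=C(C[Si](C)(C)C)[C@H](CCO[Si](c1ccccc1)(c1ccccc1)C(C)(C)C)O[O+]=C(C)C[C@H](C)CCC[C@@H](C)CCCCc1ccccc1 | intermediate (not isolated)
20 | tert-butyl(2-{(3S,6R)-6-[(2R,6S)-2,6-dimethyl-10-phenyldecyl]-6-methyl-4-methylidene-1,2-dioxan-3-yl}ethoxy)diphenylsilane | C[C@@H](CCCCc1ccccc1)CCC[C@@H](C)C[C@]1(C)CC(=C)[C@H](CCO[Si](c2ccccc2)(c2ccccc2)C(C)(C)C)OO1 | intermediate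
21 | tert-butyl(2-{(3S,4S,6R)-6-[(2R,6S)-2,6-dimethyl-10-phenyldecyl]-4,6-dimethyl-1,2-dioxan-3-yl}ethoxy)diphenylsilane | C[C@@H](CCCCc1ccccc1)CCC[C@@H](C)C[C@]1(C)C[C@H](C)[C@H](CCO[Si](c2ccccc2)(c2ccccc2)C(C)(C)C)OO1 | intermediate
22 | 2-{(3S,4S,6R)-6-[(2R,6S)-2,6-dimethyl-10-phenyldecyl]-4,6-dimethyl-1,2-dioxan-3-yl}ethan-1-ol | C[C@@H](CCCCc1ccccc1)CCC[C@@H](C)C[C@]1(C)C[C@H](C)[C@H](CCO)OO1 | intermediate
23 | 2-{(3S,4S,6R)-6-[(2R,6S)-2,6-dimethyl-10-phenyldecyl]-4,6-dimethyl-1,2-dioxan-3-yl}acetic acid | C[C@@H](CCCCc1ccccc1)CCC[C@@H](C)C[C@]1(C)C[C@H](C)[C@H](CC(=O)O)OO1 | target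

**Step count and risks**
Total: 13 steps. Longest linear sequence: 10 steps (steps 1–5 and 9–13).

Steps most likely to fail:

Step 8. The allylic mesylate may ionise or be attacked in the SN2′ sense, which would erode configurational purity or give the transposed primary hydroperoxide. E2 elimination to the diene, a second alkylation to the dialkyl peroxide and base-induced decomposition of the free hydroperoxide may also compete. The fallback sets out from 15 (through mesylate 16) and returns at 17. The mesylate is displaced with the mono-protected nucleophile 2-methoxyprop-2-yl hydroperoxide (CsOH·H2O, DMF, 0 °C), which can alkylate only once and works in a non-aqueous, much less basic medium. This should give the mixed perketal tert-butyl({(3S)-3-[(2-methoxypropan-2-yl)peroxy]-4-[(trimethylsilyl)methyl]pent-4-en-1-yl}oxy)diphenylsilane F1. Compound F1 is then unmasked to 17 with AcOH/THF/H2O at rt.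

Step 10. The mixed ketal may cleave on the peroxide side, releasing the hydroperoxide fragment and an oxocarbenium ion that is allylated intermolecularly. The allylsilane may be protodesilylated before ring closure, and discrimination between methyl and chain at the cationic carbon may be modest. The fallback sets out from 17 and ketone 9 and returns at 20. The hydroperoxide is silylated (Me3SiCl, Et3N, CH2Cl2, 0 °C) to tert-butyldiphenyl({(3S)-4-[(trimethylsilyl)methyl]-3-[(trimethylsilyl)peroxy]pent-4-en-1-yl}oxy)silane F2. Compound F2 is condensed directly with 9 under TMSOTf (CH2Cl2, −78 → −40 °C) in a silyl-modified Sakurai-type annulation. The silylated peroxy hemiketal formed in the flask can ionise only by irreversible loss of silanolate, so the cation is generated without a methoxy leaving group and without isolating a peroxyketal. If discrimination at C6 stays modest in either variant, the C6 epimer is removed by chromatography at 20 or 21.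

Step 11. Hydrogen transfer may show poor facial selectivity, because the chair with axial arm and axial C6 methyl exposes neither face cleanly, and reduction of the hindered 1,1-disubstituted alkene may be sluggish while diimide disproportionates. The fallback sets out from 20 and returns at 22. The order of the last operations is inverted: desilylation (HF·pyridine, THF, 0 °C → rt) first gives 2-{(3S,6R)-6-[(2R,6S)-2,6-dimethyl-10-phenyldecyl]-6-methyl-4-methylidene-1,2-dioxan-3-yl}ethan-1-ol F3. The stereo-determining diimide reduction (2-nitrobenzenesulfonyl hydrazide, Et3N, CH2Cl2, rt) is then run on F3, which should give 22 directly. With the free alcohol the face selection no longer depends on the bulky silyl ether, and the C4 epimers should be easier to separate as alcohols.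

**Further compounds**
F1 | step 8 | tert-butyl({(3S)-3-[(2-methoxypropan-2-yl)peroxy]-4-[(trimethylsilyl)methyl]pent-4-en-1-yl}oxy)diphenylsilane | C=C(C[Si](C)(C)C)[C@H](CCO[Si](c1ccccc1)(c1ccccc1)C(C)(C)C)OOC(C)(C)OC
F2 | step 10 | tert-butyldiphenyl({(3S)-4-[(trimethylsilyl)methyl]-3-[(trimethylsilyl)peroxy]pent-4-en-1-yl}oxy)silane | C=C(C[Si](C)(C)C)[C@H](CCO[Si](c1ccccc1)(c1ccccc1)C(C)(C)C)OO[Si](C)(C)C
F3 | step 11 | 2-{(3S,6R)-6-[(2R,6S)-2,6-dimethyl-10-phenyldecyl]-6-methyl-4-methylidene-1,2-dioxan-3-yl}ethan-1-ol | C[C@@H](CCCCc1ccccc1)CCC[C@@H](C)C[C@]1(C)CC(=C)[C@H](CCO)OO1
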